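## Retrosynthetic overview

1. The strategy rests on the E-trisubstituted C3′=C4′ alkene, with CH3 on C4′ (chain carbons counted outward from oxane C5). It is read as a terminal alkyne C3′≡C4′, a methyl group and a primary C2′ radical. C2′ lies two CH2 groups from ring C5, where a propanoic acid arm can leave as CO2.
2. Key disconnection: C4′–CH3 and C2′–C3′ are made in one flask. The C3′–C13′ enyne is methylaluminated, aluminium is exchanged for zinc, and nickel couples the product with the N-hydroxyphthalimide ester of the ring acid.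
3. Enyne: C7′–C8′ comes from a Shapiro vinyllithium (6-methylhept-5-en-2-one) and a C-silylated pent-4-ynoic Weinreb amide. C7′ (R) comes from a CBS reduction.
4. Oxane (the only ring, closed before the coupling): C5 is set by an oxazolidinone-controlled Michael addition that builds a mixed methyl/tert-butyl 4-substituted heptanedioate. The O1–C2 bond closes as a δ-lactone, and acetate-enolate addition with axial silane reduction sets C2 trans to C5.
5. Endgame: α-methylenation of the acetate arm, desilylation, saponification.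

Key step: step 16

Remark on the chemistry: a symmetrical dimethyl 4-(hydroxymethyl)heptanedioate would lactonise to a racemate. The two arms are therefore differentiated from the start (methyl versus tert-butyl ester) on an auxiliary-set centre. Locants used: oxane O1, C2 (acetate/acrylate side), C5 (side chain), chain C1′–C13′.

## Fragment A: enyne

Step 1
Reactants: 1 6-methylhept-5-en-2-one
Product: 2 N′-[(2E)-6-methylhept-5-en-2-ylidene]-2,4,6-tri(propan-2-yl)benzenesulfonohydrazide (trisylhydrazone)
Conditions: TrisNHNH2 (1.0 equiv), cat. HCl, MeOH, 0 °C → rt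
Reagents that add atoms: 2,4,6-tri(propan-2-yl)benzenesulfonohydrazide, CC(C)c1cc(C(C)C)c(S(=O)(=O)NN)c(C(C)C)c1
Why: Acid-catalysed hydrazone condensation, which should place the bulky arylsulfonamide anti to the longer chain (E isomer) and so direct the later syn deprotonation to the methyl group.

Step 2
Reactants: 3 pent-4-ynoic acid
Product: 6 5-(trimethylsilyl)pent-4-ynoic acid, via dilithio salt 4 (not isolated), via silyl ester 5 (not isolated)
Conditions: n-BuLi (2.1 equiv), THF, −78 °C; Me3SiCl (2.5 equiv), −78 °C → rt; 1 M HCl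
Reagents that add atoms: chlorotrimethylsilane, C[Si](C)(C)Cl
Why: Double deprotonation (O–H, then alkyne C–H) and silylation of both anionic sites is the standard C-silylation of a terminal alkyne, and only the labile silyl ester is hydrolysed in the acidic work-up, so the alkyne no longer carries a proton that would quench the vinyllithium of step 4.

Step 3
Reactants: 6 5-(trimethylsilyl)pent-4-ynoic acid
Product: 7 N-methoxy-N-methyl-5-(trimethylsilyl)pent-4-ynamide
Conditions: MeNH(OMe)·HCl, EDC·HCl, Et3N, CH2Cl2, 0 °C → rt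
Reagents that add atoms: N,O-dimethylhydroxylamine hydrochloride, CNOC.Cl
Why: Carbodiimide amide coupling gives the Weinreb amide, whose chelated tetrahedral adduct should stop an organolithium addition at the ketone stage.

Step 4
Reactants: 2 trisylhydrazone; 7 N-methoxy-N-methyl-5-(trimethylsilyl)pent-4-ynamide
Product: 9 10-methyl-6-methylidene-1-(trimethylsilyl)undec-9-en-1-yn-5-one, via vinyllithium 8 (not isolated)
Conditions: 2 (1.3 equiv), n-BuLi (2.7 equiv), THF, −78 → 0 °C (N2 evolution); −78 °C, 7 (1.0 equiv), → 0 °C; inverse quench into cold 1 M HCl/Et2O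
Reagents that add atoms: none
Why: Shapiro reaction followed by Weinreb ketone synthesis, in which the dianion formed at the methyl carbon loses sulfinate and N2 to give the 1,1-disubstituted vinyllithium regioselectively, acylation forms C7′–C8′ without over-addition, and the acidic inverse quench protonates the released MeNHOMe before it can add to the new enone.

Step 5
Reactants: 9 10-methyl-6-methylidene-1-(trimethylsilyl)undec-9-en-1-yn-5-one
Product: 10 (5R)-10-methyl-6-methylidene-1-(trimethylsilyl)undec-9-en-1-yn-5-ol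
Conditions: (3aS)-1-methyl-3,3-diphenyltetrahydro-1H,3H-pyrrolo[1,2-c][1,3,2]oxazaborole ((S)-CBS catalyst, 20 mol %), catecholborane (1.8 equiv), toluene, −78 °C; MeOH, then aq. NaOH wash
Reagents that add atoms: none
Why: Corey–Bakshi–Shibata reduction, in which the ketone should bind the ring boron anti to its larger sp2-branched α-alkylvinyl substituent so that the N-bound borane delivers hydride to one face and sets C7′ as R (the same sense as acetophenone to (R)-1-phenylethanol with the (S)-catalyst), while catecholborane at −78 °C leaves the alkenes and the silyl alkyne alone.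

Step 6
Reactants: 10 (5R)-allylic alcohol
Product: 11 tert-butyl(dimethyl){[(5R)-10-methyl-6-methylidene-1-(trimethylsilyl)undec-9-en-1-yn-5-yl]oxy}silane
Conditions: TBSCl, imidazole, cat. DMAP, DMF, rt
Reagents that add atoms: tert-butylchlorodimethylsilane, CC(C)(C)[Si](C)(C)Cl
Why: Imidazole-promoted O-silylation masks the only O–H, which would otherwise consume Me3Al and the zinc reagent, and does not touch the C7′–O bond.

Step 7
Reactants: 11 bis-silyl compound
Product: 12 tert-butyl(dimethyl){[(5R)-10-methyl-6-methylideneundec-9-en-1-yn-5-yl]oxy}silane (C3′–C13′ enyne)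
Conditions: K2CO3, MeOH, rt
Reagents that add atoms: none
Why: Methoxide-mediated protodesilylation cleaves only the C(sp)–SiMe3 bond, because the hindered tert-butyldimethylsilyl ether is stable to K2CO3/MeOH.

## Fragment B: redox-active ester

Step 8
Reactants: 13 (4S)-4-benzyl-1,3-oxazolidin-2-one; 14 methyl 5-chloro-5-oxopentanoate
Product: 15 methyl 5-[(4S)-4-benzyl-2-oxo-1,3-oxazolidin-3-yl]-5-oxopentanoate
Conditions: Et3N, DMAP (10 mol %), CH2Cl2, 0 °C → rt
Reagents that add atoms: none
Why: DMAP-catalysed N-acylation occurs at the acid chloride terminus, the methyl ester being far less electrophilic.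

Step 9
Reactants: 15 imide; 16 tert-butyl acrylate
Product: 18 1-tert-butyl 7-methyl (4R)-4-{[(4S)-4-benzyl-2-oxo-1,3-oxazolidin-3-yl]carbonyl}heptanedioate, via chlorotitanium Z-enolate 17 (not isolated)
Conditions: TiCl4/Ti(OiPr)4 (3:1, giving TiCl3(OiPr), 1.05 equiv), iPr2NEt (1.1 equiv), CH2Cl2, 0 °C; 16 (2 equiv), 0 °C → rt; aq. NH4Cl
Reagents that add atoms: none
Why: Auxiliary-controlled Michael addition of a chlorotitanium enolate (Evans oxazolidinone chemistry), in which soft enolisation occurs only at the chelated imide to give the Z-enolate, the benzyl group blocks one face and the acrylate adds to the other, setting ring C5 with the tert-butyl ester arm (future C1′–C2′) and the methyl ester arm (future C4–C3–C2) in the required sense.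

Step 10
Reactants: 18 Michael adduct
Product: 20 (2R)-5-tert-butoxy-2-(3-methoxy-3-oxopropyl)-5-oxopentanoic acid, via peroxy acid 19 (not isolated)
Conditions: LiOH, H2O2, THF/H2O, 0 °C; aq. Na2SO3; 1 M HCl to pH 3
Reagents that add atoms: hydrogen peroxide, OO
Why: Hydroperoxide cleavage of the exocyclic imide carbonyl is the standard epimerisation-free auxiliary removal, the methyl ester surviving because hydroperoxide leaves its tetrahedral adduct faster than methoxide does and the tert-butyl ester because it is too hindered.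

Step 11
Reactants: 20 half-acid
Product: 22 tert-butyl 3-[(3R)-6-oxooxan-3-yl]propanoate, via hydroxy diester 21 (not isolated)
Conditions: BH3·THF (1.3 equiv), THF, −15 → 0 °C; MeOH, concentrate; PPTS (10 mol %), toluene, 60 °C
Reagents that add atoms: none
Why: Borane reduces the free acid chemoselectively through its acyloxyborane beside both esters, and mild acid-catalysed lactonisation (6-exo-trig acyl substitution) then engages only the methyl ester because the tert-butyl ester resists acyl substitution, so the oxane closes towards the correct arm with C5 untouched.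

Step 12
Reactants: 22 lactone; 23 methyl acetate
Product: 25 methyl 2-[(5R)-5-(3-tert-butoxy-3-oxopropyl)-2-hydroxyoxan-2-yl]acetate (hemiketal, anomeric mixture), via lithium enolate 24 (not isolated)
Conditions: LiN(iPr)2 (2.6 equiv), 23 (2.5 equiv), THF, −78 °C; 22, −78 °C; aq. NH4Cl
Reagents that add atoms: none
Why: Claisen-type addition of an ester enolate to a δ-lactone, in which the lactone is the most electrophilic carbonyl, the tert-butyl ester is inert at −78 °C, and the adduct is shielded from a second addition as its β-keto ester enolate before closing to the hemiketal on quench.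

Step 13
Reactants: 25 hemiketal
Product: 26 tert-butyl 3-[(3R,6R)-6-(2-methoxy-2-oxoethyl)oxan-3-yl]propanoate (2,5-trans oxane)
Conditions: Et3SiH (5 equiv), BF3·OEt2 (2.5 equiv), CH2Cl2, −78 → −30 °C
Reagents that add atoms: none
Why: Lewis-acid-promoted ionic reduction of a hemiketal, in which BF3 ionises C2–OH to the cyclic oxocarbenium ion, its half-chair carries the C5 arm pseudo-equatorial, and silane hydride enters along the axial trajectory, leaving the acetate arm equatorial and setting C2 trans to C5.

Step 14
Reactants: 26 mixed diester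
Product: 27 3-[(3R,6R)-6-(2-methoxy-2-oxoethyl)oxan-3-yl]propanoic acid
Conditions: TFA/CH2Cl2 (1:4), 0 °C → rt
Reagents that add atoms: none
Why: Acidolysis of the tert-butyl ester through the tert-butyl cation (AAL1) frees the propanoic acid, while the methyl ester and the oxane are stable to TFA.

Step 15
Reactants: 27 ring acid
Product: 28 1,3-dioxoisoindolin-2-yl 3-[(3R,6R)-6-(2-methoxy-2-oxoethyl)oxan-3-yl]propanoate
Conditions: N-hydroxyphthalimide, DIC, DMAP (10 mol %), CH2Cl2, rt
Reagents that add atoms: N-hydroxyphthalimide, O=C1c2ccccc2C(=O)N1O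
Why: Carbodiimide (Steglich-type) esterification gives the isolable redox-active ester of the primary acid.

## Union and endgame

Step 16
Reactants: 12 enyne; 29 trimethylaluminium; 28 N-hydroxyphthalimide ester
Product: 32 methyl 2-[(2R,5S)-5-{(3E,7R)-7-[(tert-butyldimethylsilyl)oxy]-4,12-dimethyl-8-methylidenetrideca-3,11-dien-1-yl}oxan-2-yl]acetate, via alkenylalane 30 (not isolated), via alkenylzinc chloride 31 (not isolated)
Conditions: 12 (2.0 equiv), Me3Al (2 equiv per 12), Cp2ZrCl2 (20 mol %), CH2Cl2, 0 °C → rt; volatiles removed in vacuo, hexane extract filtered; ZnCl2 (1.0 equiv per 12, THF), 0 °C; 28 (1.0 equiv), Ni(acac)2 (10 mol %), 2,2′-bipyridine (10 mol %), THF/DMF, rt; aq. NH4Cl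
Reagents that add atoms: trimethylaluminium (29, supplies the C4′ methyl group), C[Al](C)C
Why: Proposed new method: the three stages are each established (Negishi zirconium-catalysed methylalumination of 1-alkynes, aluminium-to-zinc exchange of alkenylalanes with ZnCl2, and nickel-catalysed decarboxylative alkenylation of primary N-hydroxyphthalimide esters with alkenylzinc halides, the last being the closest known reaction type), and the untested element is feeding the alane-derived zinc reagent, with its aluminium by-product, to the redox-active ester in one flask. A cationic methylzirconocene formed from Cp2ZrCl2 and Me3Al adds CH3 and metal to the same face of C3′≡C4′, CH3 going to the substituted carbon C4′ and, after zirconium-to-aluminium exchange, AlMe2 residing on C3′, so that 30 already has the E geometry. ZnCl2 then takes over the sp2 carbon ligand to give 31 and Me2AlCl, 31 alkenylates nickel, the electron-rich alkenylnickel reduces 28 by single-electron transfer, the radical anion breaks up into phthalimide anion, CO2 and the primary C2′ radical, and capture of that radical at nickel followed by reductive elimination from trivalent nickel forms C2′–C3′ with retention at the alkene. No ring is closed and no stereocentre is created; the only stereochemical element made is the E alkene, controlled by the syn carbometalation, and C5, C2 and C7′ are spectators because C1′ insulates the radical site from C5. The step needs reaction at the terminal alkyne only and CH3 delivery to C4′, which the unhindered propargylic CH2 and the inertness of the 1,1-disubstituted and trisubstituted alkenes, the silyl ether and the methyl ester should secure. It also needs alkenyl rather than methyl transfer to nickel and no Al–CH3 attack on the activated ester, for which excess Me3Al is stripped in vacuo, zirconocene salts are filtered off and the coupling is run in THF/DMF, donors that tie up Me2AlCl.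

Step 17
Reactants: 32 coupled methyl ester
Product: 34 methyl 3-(dimethylamino)-2-[(2R,5S)-5-{(3E,7R)-7-[(tert-butyldimethylsilyl)oxy]-4,12-dimethyl-8-methylidenetrideca-3,11-dien-1-yl}oxan-2-yl]propanoate (mixture at the new α-carbon), via lithium enolate 33 (not isolated)
Conditions: LiN(iPr)2 (1.2 equiv), THF, −78 °C; finely ground CH2=NMe2+ I− (Eschenmoser's salt, 3 equiv), −78 → −20 °C
Reagents that add atoms: N,N-dimethylmethyleneiminium iodide, C=[N+](C)C.[I-]
Why: Mannich reaction of an ester lithium enolate with a preformed iminium salt, in which kinetic deprotonation takes the only acidic C–H, the lithium enolate of the β-alkoxy ester is expected to keep its C2–O bond at low temperature, and the new α-centre is of no consequence because it becomes sp2 in step 18.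

Step 18
Reactants: 34 Mannich base
Product: 36 methyl 2-[(2R,5S)-5-{(3E,7R)-7-[(tert-butyldimethylsilyl)oxy]-4,12-dimethyl-8-methylidenetrideca-3,11-dien-1-yl}oxan-2-yl]prop-2-enoate, via ammonium iodide 35 (not isolated)
Conditions: MeI (10 equiv), CH2Cl2, rt; concentrate; DBU (2 equiv), CH2Cl2, rt
Reagents that add atoms: none
Why: N-Methylation followed by base-induced E1cB (Hofmann-type) elimination expels trimethylamine, a far better leaving group than the ring alkoxide, and should deliver the α-methylene ester without disturbing C2.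

Step 19
Reactants: 36 silyl ether
Product: 37 methyl 2-{(2R,5S)-5-[(3E,7R)-7-hydroxy-4,12-dimethyl-8-methylidenetrideca-3,11-dien-1-yl]oxan-2-yl}prop-2-enoate
Conditions: Bu4NF (1.5 equiv), THF, 0 °C → rt; aq. NH4Cl
Reagents that add atoms: none
Why: Fluoride-driven desilylation breaks the Si–O and not the C7′–O bond, so the R configuration of the allylic alcohol is retained.

Step 20
Reactants: 37 hydroxy ester
Product: 38 2-{(2R,5S)-5-[(3E,7R)-7-hydroxy-4,12-dimethyl-8-methylidenetrideca-3,11-dien-1-yl]oxan-2-yl}prop-2-enoic acid (target)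
Conditions: LiOH·H2O, THF/H2O, rt; cold 1 M HCl to pH 3–4
Reagents that add atoms: lithium hydroxide, [Li+].[OH-]
Why: BAC2 saponification of the methyl ester, in which the α-carbon bears no proton so that neither elimination of the ring oxygen nor epimerisation at C2 has a pathway, and the brief cold acidification spares the allylic alcohol.

## Compound list

1 | 6-methylhept-5-en-2-one | CC(=O)CCC=C(C)C | starting material
2 | N′-[(2E)-6-methylhept-5-en-2-ylidene]-2,4,6-tri(propan-2-yl)benzenesulfonohydrazide | C/C(CCC=C(C)C)=N\NS(=O)(=O)c1c(C(C)C)cc(C(C)C)cc1C(C)C | intermediate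
3 | pent-4-ynoic acid | C#CCCC(=O)O | starting material
4 | lithium 5-lithiopent-4-ynoate | [Li]C#CCCC(=O)O[Li] | intermediate (not isolated)
5 | trimethylsilyl 5-(trimethylsilyl)pent-4-ynoate | C[Si](C)(C)C#CCCC(=O)O[Si](C)(C)C | intermediate (not isolated)
6 | 5-(trimethylsilyl)pent-4-ynoic acid | C[Si](C)(C)C#CCCC(=O)O | intermediate
7 | N-methoxy-N-methyl-5-(trimethylsilyl)pent-4-ynamide | CON(C)C(=O)CCC#C[Si](C)(C)C | intermediate
8 | (6-methylhepta-1,5-dien-2-yl)lithium | [Li]C(=C)CCC=C(C)C | intermediate (not isolated)
9 | 10-methyl-6-methylidene-1-(trimethylsilyl)undec-9-en-1-yn-5-one | C=C(CCC=C(C)C)C(=O)CCC#C[Si](C)(C)C | intermediate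
10 | (5R)-10-methyl-6-methylidene-1-(trimethylsilyl)undec-9-en-1-yn-5-ol | C=C(CCC=C(C)C)[C@H](O)CCC#C[Si](C)(C)C | intermediate
11 | tert-butyl(dimethyl){[(5R)-10-methyl-6-methylidene-1-(trimethylsilyl)undec-9-en-1-yn-5-yl]oxy}silane | C=C(CCC=C(C)C)[C@H](O[Si](C)(C)C(C)(C)C)CCC#C[Si](C)(C)C | intermediate
12 | tert-butyl(dimethyl){[(5R)-10-methyl-6-methylideneundec-9-en-1-yn-5-yl]oxy}silane | C=C(CCC=C(C)C)[C@H](O[Si](C)(C)C(C)(C)C)CCC#C | intermediate
13 | (4S)-4-benzyl-1,3-oxazolidin-2-one | O=C1N[C@@H](Cc2ccccc2)CO1 | starting material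
14 | methyl 5-chloro-5-oxopentanoate | COC(=O)CCCC(=O)Cl | starting material
15 | methyl 5-[(4S)-4-benzyl-2-oxo-1,3-oxazolidin-3-yl]-5-oxopentanoate | COC(=O)CCCC(=O)N1C(=O)OC[C@@H]1Cc1ccccc1 | intermediate
16 | tert-butyl acrylate | C=CC(=O)OC(C)(C)C | starting material
17 | dichloro(propan-2-olato)titanium Z-enolate of 15 | COC(=O)CC/C=C(\O[Ti](Cl)(Cl)OC(C)C)N1C(=O)OC[C@@H]1Cc1ccccc1 | intermediate (not isolated)
18 | 1-tert-butyl 7-methyl (4R)-4-{[(4S)-4-benzyl-2-oxo-1,3-oxazolidin-3-yl]carbonyl}heptanedioate | COC(=O)CC[C@H](CCC(=O)OC(C)(C)C)C(=O)N1C(=O)OC[C@@H]1Cc1ccccc1 | intermediate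
19 | (2R)-5-tert-butoxy-2-(3-methoxy-3-oxopropyl)-5-oxopentaneperoxoic acid | COC(=O)CC[C@H](CCC(=O)OC(C)(C)C)C(=O)OO | intermediate (not isolated)
20 | (2R)-5-tert-butoxy-2-(3-methoxy-3-oxopropyl)-5-oxopentanoic acid | COC(=O)CC[C@H](CCC(=O)OC(C)(C)C)C(=O)O | intermediate
21 | 1-tert-butyl 7-methyl (4R)-4-(hydroxymethyl)heptanedioate | COC(=O)CC[C@H](CCC(=O)OC(C)(C)C)CO | intermediate (not isolated)
22 | tert-butyl 3-[(3R)-6-oxooxan-3-yl]propanoate | O=C1CC[C@H](CCC(=O)OC(C)(C)C)CO1 | intermediate
23 | methyl acetate | CC(=O)OC | starting material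
24 | lithium 1-methoxyethen-1-olate | C=C(OC)O[Li] | intermediate (not isolated)
25 | methyl 2-[(5R)-5-(3-tert-butoxy-3-oxopropyl)-2-hydroxyoxan-2-yl]acetate | COC(=O)CC1(O)CC[C@H](CCC(=O)OC(C)(C)C)CO1 | intermediate
26 | tert-butyl 3-[(3R,6R)-6-(2-methoxy-2-oxoethyl)oxan-3-yl]propanoate | CC(C)(C)OC(=O)CC[C@H]1CC[C@H](CC(=O)OC)OC1 | intermediate
27 | 3-[(3R,6R)-6-(2-methoxy-2-oxoethyl)oxan-3-yl]propanoic acid | O=C(O)CC[C@H]1CC[C@H](CC(=O)OC)OC1 | intermediate
28 | 1,3-dioxoisoindolin-2-yl 3-[(3R,6R)-6-(2-methoxy-2-oxoethyl)oxan-3-yl]propanoate | O=C(CC[C@H]1CC[C@H](CC(=O)OC)OC1)ON1C(=O)c2ccccc2C1=O | intermediate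
29 | trimethylaluminium | C[Al](C)C | starting material
30 | [(1E,5R)-5-(tert-butyldimethylsilyloxy)-2,10-dimethyl-6-methylideneundeca-1,9-dien-1-yl]dimethylaluminium | C=C(CCC=C(C)C)[C@H](O[Si](C)(C)C(C)(C)C)CC/C(C)=C/[Al](C)C | intermediate (not isolated)
31 | chloro[(1E,5R)-5-(tert-butyldimethylsilyloxy)-2,10-dimethyl-6-methylideneundeca-1,9-dien-1-yl]zinc | C=C(CCC=C(C)C)[C@H](O[Si](C)(C)C(C)(C)C)CC/C(C)=C/[Zn]Cl | intermediate (not isolated)
32 | methyl 2-[(2R,5S)-5-{(3E,7R)-7-[(tert-butyldimethylsilyl)oxy]-4,12-dimethyl-8-methylidenetrideca-3,11-dien-1-yl}oxan-2-yl]acetate | C=C(CCC=C(C)C)[C@H](O[Si](C)(C)C(C)(C)C)CC/C(C)=C/CC[C@H]1CC[C@H](CC(=O)OC)OC1 | intermediate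
33 | lithium enolate of 32 | C=C(CCC=C(C)C)[C@H](O[Si](C)(C)C(C)(C)C)CC/C(C)=C/CC[C@H]1CC[C@H](C=C(OC)O[Li])OC1 | intermediate (not isolated)
34 | methyl 3-(dimethylamino)-2-[(2R,5S)-5-{(3E,7R)-7-[(tert-butyldimethylsilyl)oxy]-4,12-dimethyl-8-methylidenetrideca-3,11-dien-1-yl}oxan-2-yl]propanoate | C=C(CCC=C(C)C)[C@H](O[Si](C)(C)C(C)(C)C)CC/C(C)=C/CC[C@H]1CC[C@H](C(CN(C)C)C(=O)OC)OC1 | intermediate
35 | trimethylammonium iodide derived from 34 | C=C(CCC=C(C)C)[C@H](O[Si](C)(C)C(C)(C)C)CC/C(C)=C/CC[C@H]1CC[C@H](C(C[N+](C)(C)C)C(=O)OC)OC1.[I-] | intermediate (not isolated)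
36 | methyl 2-[(2R,5S)-5-{(3E,7R)-7-[(tert-butyldimethylsilyl)oxy]-4,12-dimethyl-8-methylidenetrideca-3,11-dien-1-yl}oxan-2-yl]prop-2-enoate | C=C(CCC=C(C)C)[C@H](O[Si](C)(C)C(C)(C)C)CC/C(C)=C/CC[C@H]1CC[C@H](C(=C)C(=O)OC)OC1 | intermediate
37 | methyl 2-{(2R,5S)-5-[(3E,7R)-7-hydroxy-4,12-dimethyl-8-methylidenetrideca-3,11-dien-1-yl]oxan-2-yl}prop-2-enoate | C=C(CCC=C(C)C)[C@H](O)CC/C(C)=C/CC[C@H]1CC[C@H](C(=C)C(=O)OC)OC1 | intermediate
38 | 2-{(2R,5S)-5-[(3E,7R)-7-hydroxy-4,12-dimethyl-8-methylidenetrideca-3,11-dien-1-yl]oxan-2-yl}prop-2-enoic acid | C=C(CCC=C(C)C)[C@H](O)CC/C(C)=C/CC[C@H]1CC[C@H](C(=C)C(=O)O)OC1 | target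

## Step count

Total step count: 20.
Longest linear sequence: 13 steps (steps 8–20, from 13 and 14). The enyne branch contributes 11 steps (steps 2–7, then 16–20), with step 1 feeding step 4.

## Steps most likely to fail

**1. Step 16 (labelled step).** Three processes may intervene:
- Methyl instead of alkenyl may pass from the mixed aluminium/zinc reagent to nickel.
- Residual Al–CH3 may attack the activated ester at its acyl carbon.
- Zirconocene residues may stall the nickel cycle.

The fallback uses known chemistry and separates the stages. It sets out from 12. The methylalumination is run alone to 30 and quenched with I2 (THF, −30 °C) to give tert-butyl{[(1E,5R)-1-iodo-2,10-dimethyl-6-methylideneundeca-1,9-dien-5-yl]oxy}dimethylsilane F1, which is purified. Iodine–lithium exchange (t-BuLi, 2 equiv, Et2O, −78 °C) gives the alkenyllithium F2. ZnCl2 in THF converts it into 31 free of aluminium and zirconium. The documented Ni(acac)2/2,2′-bipyridine coupling with 28 then returns to the route at 32.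

**2. Step 17.** While the mixture warms enough for the sparingly soluble iminium salt to react, the enolate may expel the ring alkoxide. This retro-oxa-Michael ring opening would lose material or erode the C2 configuration on reclosure.

The fallback avoids any metal enolate and sets out from 32:
- iBu2AlH (1.05 equiv, CH2Cl2, −78 °C) gives the aldehyde 2-[(2R,5S)-5-{…}oxan-2-yl]acetaldehyde F3.
- An amine-catalysed Mannich condensation–elimination (aqueous formaldehyde, pyrrolidine/propionic acid, iPrOH, 45 °C) gives the α-methylene aldehyde F4.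
- Pinnick oxidation (NaClO2, NaH2PO4, 2-methylbut-2-ene, t-BuOH/H2O) gives the silyl-protected acrylic acid F5.
- Bu4NF in THF returns to the route at 38.

**3. Step 5.** Facial selectivity may be poor because both ketone substituents are flexible chains, and conjugate reduction of the s-cis enone may compete. Any erosion would appear later as an inseparable C7′ epimer.

## Further compounds

F1 | step 16 | tert-butyl{[(1E,5R)-1-iodo-2,10-dimethyl-6-methylideneundeca-1,9-dien-5-yl]oxy}dimethylsilane | C=C(CCC=C(C)C)[C@H](O[Si](C)(C)C(C)(C)C)CC/C(C)=C/I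
F2 | step 16 | [(1E,5R)-5-(tert-butyldimethylsilyloxy)-2,10-dimethyl-6-methylideneundeca-1,9-dien-1-yl]lithium | C=C(CCC=C(C)C)[C@H](O[Si](C)(C)C(C)(C)C)CC/C(C)=C/[Li]
F3 | step 17 | 2-[(2R,5S)-5-{(3E,7R)-7-[(tert-butyldimethylsilyl)oxy]-4,12-dimethyl-8-methylidenetrideca-3,11-dien-1-yl}oxan-2-yl]acetaldehyde | C=C(CCC=C(C)C)[C@H](O[Si](C)(C)C(C)(C)C)CC/C(C)=C/CC[C@H]1CC[C@H](CC=O)OC1
F4 | step 17 | 2-[(2R,5S)-5-{(3E,7R)-7-[(tert-butyldimethylsilyl)oxy]-4,12-dimethyl-8-methylidenetrideca-3,11-dien-1-yl}oxan-2-yl]prop-2-enal | C=C(CCC=C(C)C)[C@H](O[Si](C)(C)C(C)(C)C)CC/C(C)=C/CC[C@H]1CC[C@H](C(=C)C=O)OC1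
F5 | step 17 | 2-[(2R,5S)-5-{(3E,7R)-7-[(tert-butyldimethylsilyl)oxy]-4,12-dimethyl-8-methylidenetrideca-3,11-dien-1-yl}oxan-2-yl]prop-2-enoic acid | C=C(CCC=C(C)C)[C@H](O[Si](C)(C)C(C)(C)C)CC/C(C)=C/CC[C@H]1CC[C@H](C(=C)C(=O)O)OC1
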